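**Retrosynthetic overview**
1. Target ⇐ selective 7‑O‑acetylation of the labdadiene‑6β,7β,8α‑triol ⇐ C11–C12 nickel cross‑electrophile coupling of an 11‑iodo drimane triol with (E)‑1‑bromo‑2‑methylbuta‑1,3‑diene.
2. 6β,7β‑Diol ⇐ α‑face hydride reduction of a 6,7‑dione (the same hydride frees C11 as CH2OH from the chiral imide); the 7,8‑oxygens ⇐ α‑face osmylation of a drim‑7‑en‑6‑one.
3. Rings A and B together ⇐ chelation‑controlled intramolecular [4+2] (Mukaiyama–Michael/ring closure) of an acyclic 1‑methoxy‑3‑silyloxy diene onto a β,β‑disubstituted N‑enoyl oxazolidinone: C5–C10 (ring A) and C8–C9 (ring B) form in one operation and fix C10, C9 and C5.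
4. Acyclic triene ⇐ SN1 tert‑alkylation of a Danishefsky‑type diene by the tertiary chloride from N‑geranoyl oxazolidinone (C4–C5 bond) ⇐ geranic acid.

Assumption: (E)‑geranic acid of high E purity is taken as commercial; decalin compounds carry drimane/labdane numbering (C11 on C9, C17 on C8, C18/C19 on C4, C20 on C10) with α/β descriptors on the natural 5α‑H, 10β‑CH3 framework.

**Step 1**
Reactants: 1 (2E)‑3,7‑dimethylocta‑2,6‑dienoic acid (geranic acid); 2 (4S)‑4‑benzyl‑1,3‑oxazolidin‑2‑one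
Product: 4 (4S)‑4‑benzyl‑3‑[(2E)‑3,7‑dimethylocta‑2,6‑dienoyl]‑1,3‑oxazolidin‑2‑one, via mixed pivalic anhydride 3 (not isolated)
Conditions: PivCl, Et3N, THF, −20 °C; then 2, LiCl, −20 °C to rt
Reagents that add atoms: none
Why: Mixed‑anhydride N‑acylation of the oxazolidinone (LiCl/Et3N soft acylation) proceeds without enolization, so the 2E geometry of the enoyl unit is kept and no new stereocenter arises.

**Step 2**
Reactants: 5 (3E)‑4‑methoxypent‑3‑en‑2‑one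
Product: 6 (3E)‑4‑methoxy‑2‑(trimethylsilyloxy)penta‑1,3‑diene
Conditions: LiN(iPr)2 (1.05 equiv), THF, −78 °C; then Me3SiCl
Reagents that add atoms: chlorotrimethylsilane, C[Si](C)(C)Cl
Why: Kinetic α′‑deprotonation of the vinylogous ester followed by O‑silylation (silyl enol ether formation) gives the Danishefsky‑type diene with a nucleophilic terminal CH2, and no stereocenter is formed.

**Step 3**
Reactants: 4 (4S)‑4‑benzyl‑3‑[(2E)‑3,7‑dimethylocta‑2,6‑dienoyl]‑1,3‑oxazolidin‑2‑one; 6 (3E)‑4‑methoxy‑2‑(trimethylsilyloxy)penta‑1,3‑diene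
Product: 8 (4S)‑4‑benzyl‑3‑[(2E,10E)‑11‑methoxy‑3,7,7‑trimethyl‑9‑oxododeca‑2,10‑dienoyl]‑1,3‑oxazolidin‑2‑one, via tertiary chloride 7 (not isolated)
Conditions: HCl (g), CH2Cl2, −20 °C; evaporate; then 6 (1.5 equiv), TiCl4 (2.2 equiv), CH2Cl2, −78 to −45 °C
Reagents that add atoms: none
Why: Markovnikov hydrochlorination of the electron‑rich trisubstituted alkene (the conjugated enoyl C=C is inert) gives a tertiary chloride that TiCl4 ionizes for SN1 capture by the terminal CH2 of the silyloxy diene (Reetz‑type α‑tert‑alkylation of a silyl enol ether), which forges the quaternary C4–C5 bond and returns the β‑methoxy enone after loss of Me3SiCl, with no stereocenter formed.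

**Step 4**
Reactants: 8 (4S)‑4‑benzyl‑3‑[(2E,10E)‑11‑methoxy‑3,7,7‑trimethyl‑9‑oxododeca‑2,10‑dienoyl]‑1,3‑oxazolidin‑2‑one
Product: 9 (4S)‑4‑benzyl‑3‑[(2E,8Z,10E)‑9‑(tert‑butyldimethylsilyloxy)‑11‑methoxy‑3,7,7‑trimethyldodeca‑2,8,10‑trienoyl]‑1,3‑oxazolidin‑2‑one
Conditions: tBuMe2SiOTf (1.2 equiv), Et3N (2 equiv), CH2Cl2, −78 to 0 °C; pentane, filtration
Reagents that add atoms: tert‑butyldimethylsilyl trifluoromethanesulfonate, CC(C)(C)[Si](C)(C)OS(=O)(=O)C(F)(F)F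
Why: Soft enolization (silyl triflate/amine silyl enol ether formation) of the ketone at its α′‑CH2, the same regiochemistry as in step 2, gives the Z enol ether with the bulky quaternary carbon anti to C7 and leaves the non‑enolizable N‑enoyl imide untouched, with no stereocenter formed.

**Step 5**
Reactants: 9 (4S)‑4‑benzyl‑3‑[(2E,8Z,10E)‑9‑(tert‑butyldimethylsilyloxy)‑11‑methoxy‑3,7,7‑trimethyldodeca‑2,8,10‑trienoyl]‑1,3‑oxazolidin‑2‑one
Product: 11 (4S)‑4‑benzyl‑3‑{[(1S,4aS,8aS)‑2,5,5,8a‑tetramethyl‑4‑oxo‑1,4,4a,5,6,7,8,8a‑octahydronaphthalen‑1‑yl]carbonyl}‑1,3‑oxazolidin‑2‑one, via cycloadduct silyl enol ether 10 (not isolated)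
Conditions: Me2AlCl (2.0 equiv), CH2Cl2, −78 to −20 °C; then 1 M HCl, THF, 0 °C to rt; chromatography to remove the minor diastereomer
Reagents that add atoms: none
Why: Proposed new method: Me2AlCl chelates the two imide carbonyls and locks the s‑cis enoyl conformer (the β‑methyl cis to C=O forbids s‑trans), so the (4S)‑benzyl group blocks the Cα‑re face and the diene terminus C5 adds to the Cα‑si/Cβ‑re face at C10 (ring A, quaternary C10 with 10β‑methyl), followed at once by C9–C8 closure (ring B, suprafacial on the E alkene, hence C11 cis to the C10 methyl and 9α‑H), after which acid hydrolyses the silyl enol ether and β‑eliminates methanol to the enone with C5 settling as the trans‑fused 5α‑H epimer next to the ketone; the closest known reactions are the Me2AlCl‑promoted asymmetric intramolecular Diels–Alder reaction of triene N‑acyloxazolidinones and the Mukaiyama–Michael/Diels–Alder chemistry of Danishefsky dienes, the new element being a β,β‑disubstituted dienophile that creates the quaternary centre.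

**Step 6**
Reactants: 11 (4S)‑4‑benzyl‑3‑{[(1S,4aS,8aS)‑2,5,5,8a‑tetramethyl‑4‑oxo‑1,4,4a,5,6,7,8,8a‑octahydronaphthalen‑1‑yl]carbonyl}‑1,3‑oxazolidin‑2‑one
Product: 12 (4S)‑4‑benzyl‑3‑(7α,8α‑dihydroxy‑6‑oxodriman‑11‑oyl)‑1,3‑oxazolidin‑2‑one
Conditions: K2OsO4·2H2O (5 mol %), NMO (2 equiv), citric acid (1 equiv), tBuOH/H2O (1:1), rt
Reagents that add atoms: N‑methylmorpholine N‑oxide, C[N+]1([O-])CCOCC1; water, O
Why: Upjohn‑type catalytic osmylation (citric‑acid‑accelerated for the electron‑poor enone) adds both oxygens syn from the α face, anti to the axial C10 methyl and the C9 acyl group, which sets 8α‑OH/8β‑CH3 and a provisional 7α‑OH.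

**Step 7**
Reactants: 12 (4S)‑4‑benzyl‑3‑(7α,8α‑dihydroxy‑6‑oxodriman‑11‑oyl)‑1,3‑oxazolidin‑2‑one
Product: 13 (4S)‑4‑benzyl‑3‑(8α‑hydroxy‑6,7‑dioxodriman‑11‑oyl)‑1,3‑oxazolidin‑2‑one
Conditions: Pr4N[RuO4] (5 mol %), NMO (1.5 equiv), 4 Å MS, CH2Cl2, rt
Reagents that add atoms: none
Why: Ley–Griffith oxidation converts the secondary α‑ketol hydroxyl into a ketone (the tertiary 8‑OH cannot be oxidized), which erases the wrong C7 configuration and gives the 6,7‑dione that rests largely as its C5=C6 enol.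

**Step 8**
Reactants: 13 (4S)‑4‑benzyl‑3‑(8α‑hydroxy‑6,7‑dioxodriman‑11‑oyl)‑1,3‑oxazolidin‑2‑one
Product: 14 drimane‑6β,7β,8α,11‑tetraol
Conditions: LiBH4 (6 equiv), THF, H2O (5 equiv), 0 °C to rt
Reagents that add atoms: none
Why: Substrate‑controlled borohydride reduction attacks both ketones from the open α face, axially at C7 (anti to the axial 8β‑methyl, giving the equatorial 7β‑OH) and equatorially at C6 (the β face is closed by the syn‑axial C4 and C10 methyls, giving the axial 6β‑OH) with the enol re‑ketonizing to the trans‑fused 5α‑H ketone before the second reduction, while the same reagent reductively cleaves the N‑acyl oxazolidinone to the C11 primary alcohol and releases auxiliary 2.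

**Step 9**
Reactants: 14 drimane‑6β,7β,8α,11‑tetraol
Product: 15 11‑iododrimane‑6β,7β,8α‑triol
Conditions: I2 (1.2 equiv), PPh3 (1.3 equiv), imidazole (2.5 equiv), THF/MeCN, 0 °C to rt
Reagents that add atoms: iodine, [I][I]
Why: Appel‑type iodination activates the primary C11 hydroxyl far faster than the hindered secondary and tertiary ones, and its neutral conditions avoid oxetane formation from the 1,3‑related 8‑OH, with no stereocenter touched.

**Step 10**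
Reactants: 16 methacrolein (2‑methylprop‑2‑enal)
Product: 18 (2E)‑3‑bromo‑2‑methylprop‑2‑enal, via 2,3‑dibromo‑2‑methylpropanal 17 (not isolated)
Conditions: Br2 (1.0 equiv), CH2Cl2, −78 to 0 °C; then Et3N (1.2 equiv), 0 °C to rt
Reagents that add atoms: bromine, BrBr
Why: Bromine addition to the alkene followed by amine‑induced dehydrobromination (bromination–elimination) gives the β‑bromo enal as the more stable E isomer with bromine anti to the formyl group.

**Step 11**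
Reactants: 18 (2E)‑3‑bromo‑2‑methylprop‑2‑enal
Product: 19 (1E)‑1‑bromo‑2‑methylbuta‑1,3‑diene
Conditions: Ph3PCH3Br, KOtBu, THF, 0 °C; then 18, 0 °C to rt; distilled as a pentane solution
Reagents that add atoms: methyltriphenylphosphonium bromide, C[P+](c1ccccc1)(c1ccccc1)c1ccccc1.[Br-]
Why: Wittig methylenation of the aldehyde leaves the trisubstituted bromoalkene geometry unchanged and so delivers the E bromodiene.

**Step 12**
Reactants: 15 11‑iododrimane‑6β,7β,8α‑triol; 19 (1E)‑1‑bromo‑2‑methylbuta‑1,3‑diene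
Product: 20 (12E)‑labda‑12,14‑diene‑6β,7β,8α‑triol
Conditions: NiBr2·dme (10 mol %), 4,4′‑di‑tert‑butyl‑2,2′‑bipyridine (10 mol %), Zn dust (2 equiv), 19 (2 equiv), DMA, rt
Reagents that add atoms: none
Why: Nickel‑catalysed reductive cross‑electrophile coupling joins the primary alkyl iodide (through its radical) to the alkenyl bromide with retention of the E geometry under neutral conditions that tolerate the three free hydroxyls, with no stereocenter touched.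

**Step 13**
Reactants: 20 (12E)‑labda‑12,14‑diene‑6β,7β,8α‑triol
Product: 21 (12E)‑6β,8α‑dihydroxylabda‑12,14‑dien‑7β‑yl acetate (CNP0225877.1)
Conditions: Ac2O (1.2 equiv), pyridine, 0 °C
Reagents that add atoms: acetic anhydride, CC(=O)OC(C)=O
Why: Kinetically controlled esterification selects the equatorial secondary 7β‑OH over the axial 6β‑OH (flanked by two syn‑axial methyl groups) and the tertiary 8α‑OH, which gives the 7‑monoacetate without touching any stereocenter.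

**Compound list**
1 | (2E)‑3,7‑dimethylocta‑2,6‑dienoic acid (geranic acid) | CC(C)=CCC/C(C)=C/C(=O)O | starting material
2 | (4S)‑4‑benzyl‑1,3‑oxazolidin‑2‑one | O=C1N[C@@H](Cc2ccccc2)CO1 | starting material
3 | (2E)‑3,7‑dimethylocta‑2,6‑dienoic pivalic anhydride | CC(C)=CCC/C(C)=C/C(=O)OC(=O)C(C)(C)C | intermediate
4 | (4S)‑4‑benzyl‑3‑[(2E)‑3,7‑dimethylocta‑2,6‑dienoyl]‑1,3‑oxazolidin‑2‑one | CC(C)=CCC/C(C)=C/C(=O)N1[C@@H](Cc2ccccc2)COC1=O | intermediate
5 | (3E)‑4‑methoxypent‑3‑en‑2‑one | CO/C(C)=C/C(C)=O | starting material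
6 | (3E)‑4‑methoxy‑2‑(trimethylsilyloxy)penta‑1,3‑diene | CO/C(C)=C/C(=C)O[Si](C)(C)C | intermediate
7 | (4S)‑4‑benzyl‑3‑[(2E)‑7‑chloro‑3,7‑dimethyloct‑2‑enoyl]‑1,3‑oxazolidin‑2‑one | CC(C)(Cl)CCC/C(C)=C/C(=O)N1[C@@H](Cc2ccccc2)COC1=O | intermediate
8 | (4S)‑4‑benzyl‑3‑[(2E,10E)‑11‑methoxy‑3,7,7‑trimethyl‑9‑oxododeca‑2,10‑dienoyl]‑1,3‑oxazolidin‑2‑one | CO/C(C)=C/C(=O)CC(C)(C)CCC/C(C)=C/C(=O)N1[C@@H](Cc2ccccc2)COC1=O | intermediate
9 | (4S)‑4‑benzyl‑3‑[(2E,8Z,10E)‑9‑(tert‑butyldimethylsilyloxy)‑11‑methoxy‑3,7,7‑trimethyldodeca‑2,8,10‑trienoyl]‑1,3‑oxazolidin‑2‑one | CO/C(C)=C/C(O[Si](C)(C)C(C)(C)C)=C/C(C)(C)CCC/C(C)=C/C(=O)N1[C@@H](Cc2ccccc2)COC1=O | intermediate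
10 | (4S)‑4‑benzyl‑3‑[6‑(tert‑butyldimethylsilyloxy)‑8β‑methoxydrim‑6‑en‑11‑oyl]‑1,3‑oxazolidin‑2‑one (the C8 epimer converges on 11 as well) | O=C(N3[C@@H](Cc4ccccc4)COC3=O)[C@H]1[C@@](C)(OC)C=C(O[Si](C)(C)C(C)(C)C)[C@H]2C(C)(C)CCC[C@@]21C | intermediate
11 | (4S)‑4‑benzyl‑3‑{[(1S,4aS,8aS)‑2,5,5,8a‑tetramethyl‑4‑oxo‑1,4,4a,5,6,7,8,8a‑octahydronaphthalen‑1‑yl]carbonyl}‑1,3‑oxazolidin‑2‑one (6‑oxodrim‑7‑en‑11‑oyl imide) | O=C(N3[C@@H](Cc4ccccc4)COC3=O)[C@H]1C(C)=CC(=O)[C@H]2C(C)(C)CCC[C@@]21C | intermediate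
12 | (4S)‑4‑benzyl‑3‑(7α,8α‑dihydroxy‑6‑oxodriman‑11‑oyl)‑1,3‑oxazolidin‑2‑one | O=C(N3[C@@H](Cc4ccccc4)COC3=O)[C@H]1[C@](C)(O)[C@H](O)C(=O)[C@H]2C(C)(C)CCC[C@@]21C | intermediate
13 | (4S)‑4‑benzyl‑3‑(8α‑hydroxy‑6,7‑dioxodriman‑11‑oyl)‑1,3‑oxazolidin‑2‑one (drawn as the diketone) | O=C(N3[C@@H](Cc4ccccc4)COC3=O)[C@H]1[C@](C)(O)C(=O)C(=O)[C@H]2C(C)(C)CCC[C@@]21C | intermediate
14 | drimane‑6β,7β,8α,11‑tetraol | OC[C@H]1[C@](C)(O)[C@@H](O)[C@@H](O)[C@H]2C(C)(C)CCC[C@@]21C | intermediate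
15 | 11‑iododrimane‑6β,7β,8α‑triol | IC[C@H]1[C@](C)(O)[C@@H](O)[C@@H](O)[C@H]2C(C)(C)CCC[C@@]21C | intermediate
16 | methacrolein (2‑methylprop‑2‑enal) | C=C(C)C=O | starting material
17 | 2,3‑dibromo‑2‑methylpropanal (racemic) | O=CC(C)(Br)CBr | intermediate
18 | (2E)‑3‑bromo‑2‑methylprop‑2‑enal | O=C/C(C)=C/Br | intermediate
19 | (1E)‑1‑bromo‑2‑methylbuta‑1,3‑diene | C=C/C(C)=C/Br | intermediate
20 | (12E)‑labda‑12,14‑diene‑6β,7β,8α‑triol | C=C/C(C)=C/C[C@H]1[C@](C)(O)[C@@H](O)[C@@H](O)[C@H]2C(C)(C)CCC[C@@]21C | intermediate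
21 | (12E)‑6β,8α‑dihydroxylabda‑12,14‑dien‑7β‑yl acetate, (5S,6S,7S,8S,9R,10S), CNP0225877.1 | C=C/C(C)=C/C[C@H]1[C@](C)(O)[C@@H](OC(C)=O)[C@@H](O)[C@H]2C(C)(C)CCC[C@@]21C | target

**Step count**
Total: 13 steps. Longest linear sequence: 10 steps (1, 3, 4, 5, 6, 7, 8, 9, 12, 13 from geranic acid); steps 2 and 10–11 are side branches.

**Three steps most likely to fail, with fallbacks**

Step 3 (tert‑alkylation of the sensitive silyloxy diene). The diene may be destroyed by TiCl4/HCl faster than it traps the cation. The fallback sets out from tertiary chloride 7 and comes back at 8, building the vinylogous ester piecewise instead. TiCl4 alkylation of commercial 2‑(trimethylsilyloxy)propene with 7 gives the methyl ketone (4S)‑4‑benzyl‑3‑[(2E)‑3,7,7‑trimethyl‑9‑oxodec‑2‑enoyl]‑1,3‑oxazolidin‑2‑one F1. Soft enolization at the methyl group (MgBr2·OEt2, iPr2NEt) and C‑acetylation with 1‑acetylbenzotriazole give the β‑diketone (4S)‑4‑benzyl‑3‑[(2E)‑3,7,7‑trimethyl‑9,11‑dioxododec‑2‑enoyl]‑1,3‑oxazolidin‑2‑one F2. HC(OMe)3 with catalytic TsOH in MeOH then converts the less hindered acetyl carbonyl into the methyl enol ether, which is 8.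

Step 5 (the bicyclization). The Lewis‑acid process may stop after the first C–C bond or fail for the β,β‑disubstituted acceptor. The fallback sets out from F8 (made as in steps 1 and 3 from 4‑benzyl‑1,3‑oxazolidin‑2‑one, its enantiomer chosen for 10S in F5) and comes back at 14, using a more electron‑rich diene in an uncatalysed thermal cycloaddition. Pyrrolidine exchanges the methoxy group of F8 to give the enaminone 4‑benzyl‑3‑[(2E,10E)‑3,7,7‑trimethyl‑9‑oxo‑11‑(pyrrolidin‑1‑yl)dodeca‑2,10‑dienoyl]‑1,3‑oxazolidin‑2‑one F3. tBuMe2SiOTf/Et3N gives the 1‑amino‑3‑silyloxy diene 4‑benzyl‑3‑[(2E,8Z,10E)‑9‑(tert‑butyldimethylsilyloxy)‑3,7,7‑trimethyl‑11‑(pyrrolidin‑1‑yl)dodeca‑2,8,10‑trienoyl]‑1,3‑oxazolidin‑2‑one F4. Heating in toluene (80–110 °C) closes both rings to the cycloadduct 4‑benzyl‑3‑[6‑(tert‑butyldimethylsilyloxy)‑8β‑(pyrrolidin‑1‑yl)drim‑6‑en‑11‑oyl]‑1,3‑oxazolidin‑2‑one F5. 1 M HCl in THF hydrolyses the enol ether and eliminates pyrrolidine to give the enone F9; facial control is weaker without chelation, so the diastereomers are separated at this point. F9 is taken on to 14 as in steps 6–8.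

Step 12 (nickel coupling with a conjugated bromodiene on a free triol). The diene may oligomerize on nickel or lose its geometry. The fallback sets out from 15 and comes back at 20, building the diene after the C11–C12 bond. The same nickel/zinc coupling with vinyl bromide gives the terminal alkene 11‑ethenyldrimane‑6β,7β,8α‑triol F6. Cross‑metathesis with methacrolein (second‑generation Hoveyda–Grubbs catalyst, CH2Cl2, 40 °C) gives the E enal (12E)‑6β,7β,8α‑trihydroxy‑15‑norlabd‑12‑en‑14‑al F7. Wittig methylenation (Ph3PCH3Br, KOtBu, excess base for the hydroxyls) then gives 20.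

**Further compounds**
F1 | step 3 | (4S)‑4‑benzyl‑3‑[(2E)‑3,7,7‑trimethyl‑9‑oxodec‑2‑enoyl]‑1,3‑oxazolidin‑2‑one | CC(=O)CC(C)(C)CCC/C(C)=C/C(=O)N1[C@@H](Cc2ccccc2)COC1=O
F2 | step 3 | (4S)‑4‑benzyl‑3‑[(2E)‑3,7,7‑trimethyl‑9,11‑dioxododec‑2‑enoyl]‑1,3‑oxazolidin‑2‑one | CC(=O)CC(=O)CC(C)(C)CCC/C(C)=C/C(=O)N1[C@@H](Cc2ccccc2)COC1=O
F3 | step 5 | 4‑benzyl‑3‑[(2E,10E)‑3,7,7‑trimethyl‑9‑oxo‑11‑(pyrrolidin‑1‑yl)dodeca‑2,10‑dienoyl]‑1,3‑oxazolidin‑2‑one (the auxiliary, a single enantiomer, is drawn without its configuration in F3–F5, F8 and F9) | C/C(=C\C(=O)CC(C)(C)CCC/C(C)=C/C(=O)N1C(Cc2ccccc2)COC1=O)N1CCCC1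
F4 | step 5 | 4‑benzyl‑3‑[(2E,8Z,10E)‑9‑(tert‑butyldimethylsilyloxy)‑3,7,7‑trimethyl‑11‑(pyrrolidin‑1‑yl)dodeca‑2,8,10‑trienoyl]‑1,3‑oxazolidin‑2‑one | C/C(=C\C(O[Si](C)(C)C(C)(C)C)=C\C(C)(C)CCC/C(C)=C/C(=O)N1C(Cc2ccccc2)COC1=O)N1CCCC1
F5 | step 5 | 4‑benzyl‑3‑[6‑(tert‑butyldimethylsilyloxy)‑8β‑(pyrrolidin‑1‑yl)drim‑6‑en‑11‑oyl]‑1,3‑oxazolidin‑2‑one | O=C(N3C(Cc4ccccc4)COC3=O)[C@H]1[C@@](C)(N5CCCC5)C=C(O[Si](C)(C)C(C)(C)C)[C@H]2C(C)(C)CCC[C@@]21C
F6 | step 12 | 11‑ethenyldrimane‑6β,7β,8α‑triol | C=CC[C@H]1[C@](C)(O)[C@@H](O)[C@@H](O)[C@H]2C(C)(C)CCC[C@@]21C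
F7 | step 12 | (12E)‑6β,7β,8α‑trihydroxy‑15‑norlabd‑12‑en‑14‑al | O=C/C(C)=C/C[C@H]1[C@](C)(O)[C@@H](O)[C@@H](O)[C@H]2C(C)(C)CCC[C@@]21C
F8 | step 5 | 4‑benzyl‑3‑[(2E,10E)‑11‑methoxy‑3,7,7‑trimethyl‑9‑oxododeca‑2,10‑dienoyl]‑1,3‑oxazolidin‑2‑one | CO/C(C)=C/C(=O)CC(C)(C)CCC/C(C)=C/C(=O)N1C(Cc2ccccc2)COC1=O
F9 | step 5 | 4‑benzyl‑3‑[(1S,4aS,8aS)‑2,5,5,8a‑tetramethyl‑4‑oxo‑1,4,4a,5,6,7,8,8a‑octahydronaphthalene‑1‑carbonyl]‑1,3‑oxazolidin‑2‑one | O=C(N3C(Cc4ccccc4)COC3=O)[C@H]1C(C)=CC(=O)[C@H]2C(C)(C)CCC[C@@]21C
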